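**Plan**

- Atom labels follow eudesmane numbering: side chain C1–C4 (C15 methyl on C4), carbocycle C5–C10 (C14 methyl on C10), lactone C11–C13 with its ring oxygen on C8, ester oxygen on C6.
- Retrosynthesis cuts, in order: the O6–acyl bond, the C11=C13 methylene, then the C6–O bond, which is traced back to a C6–C1 bond (Baeyer–Villiger). This folds the C1–C4 chain onto C6 as a 4‑methylcyclohexanone (ring C1–C6). Then C8–C9 (allylsilane/oxocarbenium closure), C6–C7 (Michael) and C5–C10 (conjugate addition) are cut.
- Forward: the temporary cyclohexenone ring is made first. One three‑component operation joins C5–C10 and C6–C7. The carbocycle C5–C10 is then closed onto the lactone acetal carbon C8, the ketone ring is expanded by oxygen insertion, the alkene is moved to C5=C10, and the seven‑membered lactone is unzipped to give O6–H and the C1–C4 chain.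
- Feature that makes the key step possible: C6 sits between C5 and C7 and is four carbons from C1, so C6/C5 can be the α/β carbons of a cyclohexanone that carries C4 as a ring stereocentre. C8, the lactone O‑bearing carbon, is the acetal carbon of a 5‑alkoxyfuranone.
- Stereochemistry: C4 comes from an organocatalytic Michael addition. C5 (temporary) and C6 follow from C4 by trans,trans conjugate addition/enolate trapping on the ring. C7 comes from the (5R)-menthyloxy acetal (anti addition), C8 from cis ring fusion, C6–O from Baeyer–Villiger retention, and the acyl stereocentre is bought.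

Key step: step 3

Remark: the acyl group in the given SMILES is (R)-2-methylbutanoyl, and the route uses (R)-2-methylbutanoic acid accordingly.

**Route**

Step 1
Reactants: 1 propanal; 2 but-3-en-2-one
Product: 3 (S)-2-methyl-5-oxohexanal
Conditions: (R)-2-(methoxydiphenylmethyl)pyrrolidine (5 mol %), ethyl 3,4-dihydroxybenzoate (20 mol %), neat, 4 °C
Reagents that add atoms: none
Why: Enamine-catalysed Michael addition of an aldehyde to a vinyl ketone; the diarylprolinol ether shields one face of the E-enamine, and the (R)-catalyst is chosen so that the new stereocentre (later C4) should be S.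

Step 2
Reactants: 3 (S)-2-methyl-5-oxohexanal
Product: 4 (S)-4-methylcyclohex-2-en-1-one
Conditions: LiOH (0.1 equiv), i-PrOH, rt
Reagents that add atoms: none
Why: Intramolecular aldol condensation (Robinson-type ring closure) of the methyl ketone onto the aldehyde; the stereocentre ends up at the γ-position and is not touched in the bond-forming events.

Step 3
Reactants: 4 (S)-4-methylcyclohex-2-en-1-one; 5 (2-bromoallyl)trimethylsilane; 6 (5R)-5-[(1R,2S,5R)-menthyloxy]furan-2(5H)-one
Product: 9 Michael adduct, 4-methyl-3-[3-(trimethylsilyl)prop-1-en-2-yl]-2-[2-(menthyloxy)-5-oxotetrahydrofuran-3-yl]cyclohexan-1-one (all-trans on the cyclohexanone, lactone substituents trans), via vinylmagnesium reagent 7 (not isolated), via magnesium enolate 8 (not isolated)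
Conditions: 5, Mg, THF, 40 °C; CuBr·SMe2 (10 mol %), 4, −78 → −40 °C; then 6, −78 → −20 °C; sat. aq NH4Cl
Reagents that add atoms: none
Why: Copper-catalysed 1,4-addition of 7 to 4 should occur anti to the C4 methyl group, and the regiodefined magnesium enolate 8 then adds through C6 to C4 of furanone 6 (Michael addition), the lactone enolate being protonated on quench. The closest known reaction types are tandem conjugate addition–Michael sequences of cuprate-derived cyclohexanone enolates, conjugate additions of this silyl-bearing vinyl reagent to enones, and enolate additions to 5-menthyloxyfuran-2(5H)-one. No ring is closed; two C–C bonds (C5–C10, C6–C7) and three stereocentres are formed. C5 is set by the C4 methyl (trans), C6 by the new C5 substituent (trans, which places C7 cis to the C4 methyl, the configuration C6 keeps through the later oxygen insertion), and C7 by the acetal carbon of 6 (attack anti to the menthyloxy group). The step needs 1,4- over 1,2-addition (copper catalysis) and C–C bond formation faster than proton exchange with the acceptor (low temperature, reactive vinylogous-carbonate acceptor). The (5R) acetal is the enantiomer whose anti face gives the C7 configuration of the target; the allylsilane is inert to the enolate chemistry.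

Step 4
Reactants: 9 Michael adduct
Product: 10 tricyclic keto lactone (cyclohexanone C1–C6 trans-fused at C5–C6 to cyclohexane C5–C10 bearing the exocyclic C10=C14 methylene; γ-lactone cis-fused at C7–C8)
Conditions: TMSOTf (0.2 equiv), CH2Cl2, −78 → −30 °C; Et3N, aq NaHCO3
Reagents that add atoms: none
Why: Intramolecular Hosomi–Sakurai reaction: TMSOTf ionises the menthyloxy acetal (acetal-selective, ketones are not allylated under these conditions) to an acyloxocarbenium ion at C8, which the allylsilane terminus C9 captures from the face carrying the tether, so the six-membered ring closes with C8 cis to the C7–C6 bond and silicon passes to menthoxide.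

Step 5
Reactants: 10 tricyclic keto lactone
Product: 11 bis-lactone (seven-membered lactone O6–C1(=O)–C2–C3–C4–C5–C6 fused to the methylenecyclohexane and γ-lactone)
Conditions: Me3SiOOSiMe3 (2 equiv), TMSOTf (0.1 equiv), CH2Cl2, −40 → −20 °C
Reagents that add atoms: bis(trimethylsilyl) peroxide, C[Si](C)(C)OO[Si](C)(C)C
Why: Baeyer–Villiger oxidation under silyl peroxide/Lewis acid conditions that leave C=C bonds alone; the more substituted α-carbon C6 migrates with retention, so the C1–C6 bond becomes the C6–O bond with the target configuration.

Step 6
Reactants: 11 bis-lactone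
Product: 12 5(10)-ene bis-lactone
Conditions: TsOH (0.1 equiv), benzene, 60 °C
Reagents that add atoms: none
Why: Acid-catalysed alkene isomerisation under thermodynamic control should move the exocyclic double bond into the tetrasubstituted endocyclic C5=C10 position (protonation gives the C10 cation, not the C5 cation next to the acyloxy carbon); this also removes the temporary C5 stereocentre.

Step 7
Reactants: 12 5(10)-ene bis-lactone
Product: 14 hydroxy acid lactone, via dilithium dicarboxylate 13 (not isolated)
Conditions: LiOH, THF–H2O, 0 °C → rt; then 1 M HCl to pH 3, rt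
Reagents that add atoms: water, O
Why: Saponification opens both lactones; on acidification the γ-hydroxy acid should reclose to the cis-fused 12,8-lactone (the arrangement found in the natural 6-hydroxy series) while the seven-membered lactone stays open, which frees O6–H and the C1 acid without touching a stereocentre.

Step 8
Reactants: 14 hydroxy acid lactone
Product: 16 diol lactone (11,13-dihydro analogue of the parent diol), via mixed carbonic anhydride 15 (not isolated)
Conditions: i-BuOCOCl, N-methylmorpholine, THF, −15 °C; then NaBH4, H2O, 0 °C
Reagents that add atoms: none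
Why: Mixed-anhydride activation followed by borohydride reduction converts the carboxylic acid into the primary alcohol chemoselectively beside the γ-lactone.

Step 9
Reactants: 16 diol lactone
Product: 17 primary TBS ether
Conditions: TBSCl, imidazole, CH2Cl2, 0 °C
Reagents that add atoms: tert-butyldimethylsilyl chloride, CC(C)(C)[Si](C)(C)Cl
Why: Silylation is selective for the primary C1 hydroxyl over the hindered secondary allylic C6 hydroxyl.

Step 10
Reactants: 17 primary TBS ether
Product: 20 α-methylene lactone (1-O-TBS ether of the parent diol), via Mannich base 18 (not isolated), via ammonium iodide 19 (not isolated)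
Conditions: LDA (2.2 equiv), THF, −78 °C; Me2N=CH2+ I−, −78 °C → rt; then MeI, MeOH, rt; then aq NaHCO3, CH2Cl2
Reagents that add atoms: N,N-dimethylmethyleneiminium iodide (Eschenmoser's salt), C[N+](C)=C.[I-]
Why: α-Methylenation of a γ-lactone by Mannich reaction of the alkoxide/lactone-enolate dianion, N-methylation and β-elimination; the C6 alkoxide is trans to the lactone, so lactone migration is not expected at low temperature.

Step 11
Reactants: 20 α-methylene lactone; 21 (R)-2-methylbutanoic acid
Product: 22 6-O-[(R)-2-methylbutanoyl] ester, TBS ether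
Conditions: DCC, DMAP (cat.), CH2Cl2, 0 °C → rt
Reagents that add atoms: none
Why: Steglich esterification of the allylic C6 hydroxyl with retention at C6; the acid stereocentre is carried over unchanged under catalytic DMAP.

Step 12
Reactants: 22 ester TBS ether
Product: 23 target compound CNP0291605.2
Conditions: HF·pyridine, THF, 0 °C
Reagents that add atoms: none
Why: Fluoride-mediated desilylation of the primary silyl ether under buffered acidic conditions that tolerate the α-methylene lactone and the allylic ester.

**Compound list**

1 | propanal | CCC=O | starting material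
2 | but-3-en-2-one | CC(=O)C=C | starting material
3 | (S)-2-methyl-5-oxohexanal | CC(=O)CC[C@H](C)C=O | intermediate
4 | (S)-4-methylcyclohex-2-en-1-one | C[C@@H]1C=CC(=O)CC1 | intermediate
5 | (2-bromoallyl)trimethylsilane | C=C(Br)C[Si](C)(C)C | starting material
6 | (5R)-5-[(1R,2S,5R)-menthyloxy]furan-2(5H)-one | O=C1C=C[C@H](O[C@@H]2C[C@H](C)CC[C@H]2C(C)C)O1 | starting material
7 | [3-(trimethylsilyl)prop-1-en-2-yl]magnesium bromide | C=C([Mg]Br)C[Si](C)(C)C | intermediate (not isolated)
8 | bromomagnesium enolate of trans-4-methyl-3-[3-(trimethylsilyl)prop-1-en-2-yl]cyclohexanone | C=C(C[Si](C)(C)C)[C@@H]1[C@@H](C)CCC(O[Mg]Br)=C1 | intermediate (not isolated)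
9 | Michael adduct (cyclohexanone with C4 methyl, C5 silylmethylvinyl and C6 lactone substituents all trans; menthyloxy trans to the cyclohexanone on the lactone) | C=C(C[Si](C)(C)C)[C@@H]1[C@@H](C)CCC(=O)[C@H]1[C@@H]2CC(=O)O[C@H]2O[C@@H]3C[C@H](C)CC[C@H]3C(C)C | intermediate
10 | tricyclic keto lactone with exocyclic C10=C14 methylene (trans ring fusion C5–C6, cis-fused γ-lactone) | C1C(=O)O[C@@H]2CC(=C)[C@@H]3[C@@H](C)CCC(=O)[C@H]3[C@H]12 | intermediate
11 | bis-lactone (seven-membered lactone from O insertion between C1 and C6) | C1C(=O)O[C@@H]2CC(=C)[C@@H]3[C@@H](C)CCC(=O)O[C@H]3[C@H]12 | intermediate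
12 | 5(10)-ene bis-lactone | C1C(=O)O[C@@H]2CC(C)=C3[C@@H](C)CCC(=O)O[C@H]3[C@H]12 | intermediate
13 | dilithium dihydroxy dicarboxylate (both lactones open) | [Li+].[Li+].[O-]C(=O)C[C@@H]1[C@H](O)CC(C)=C([C@@H](C)CCC([O-])=O)[C@H]1O | intermediate (not isolated)
14 | hydroxy acid lactone (12,8-lactone, free 6-OH, C1 carboxylic acid) | C1C(=O)O[C@@H]2CC(C)=C([C@@H](C)CCC(=O)O)[C@@H](O)[C@H]12 | intermediate
15 | isobutyl mixed carbonic anhydride of 14 | C1C(=O)O[C@@H]2CC(C)=C([C@@H](C)CCC(=O)OC(=O)OCC(C)C)[C@@H](O)[C@H]12 | intermediate (not isolated)
16 | diol lactone (1,6-diol, saturated C11) | C1C(=O)O[C@@H]2CC(C)=C([C@@H](C)CCCO)[C@@H](O)[C@H]12 | intermediate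
17 | 1-O-TBS ether of 16 | C1C(=O)O[C@@H]2CC(C)=C([C@@H](C)CCCO[Si](C)(C)C(C)(C)C)[C@@H](O)[C@H]12 | intermediate
18 | α-(dimethylaminomethyl) lactone (Mannich base, C11 epimers) | CN(C)CC1C(=O)O[C@@H]2CC(C)=C([C@@H](C)CCCO[Si](C)(C)C(C)(C)C)[C@@H](O)[C@H]12 | intermediate (not isolated)
19 | trimethylammonium iodide of 18 | C[N+](C)(C)CC1C(=O)O[C@@H]2CC(C)=C([C@@H](C)CCCO[Si](C)(C)C(C)(C)C)[C@@H](O)[C@H]12.[I-] | intermediate (not isolated)
20 | α-methylene lactone with free 6-OH and 1-O-TBS | C=C1C(=O)O[C@@H]2CC(C)=C([C@@H](C)CCCO[Si](C)(C)C(C)(C)C)[C@@H](O)[C@H]12 | intermediate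
21 | (R)-2-methylbutanoic acid | CC[C@@H](C)C(=O)O | starting material
22 | 6-O-[(R)-2-methylbutanoyl] 1-O-TBS α-methylene lactone | C=C1C(=O)O[C@@H]2CC(C)=C([C@@H](C)CCCO[Si](C)(C)C(C)(C)C)[C@@H](OC(=O)[C@H](C)CC)[C@H]12 | intermediate
23 | target, CNP0291605.2 | C=C1C(=O)O[C@@H]2CC(C)=C([C@@H](C)CCCO)[C@@H](OC(=O)[C@H](C)CC)[C@H]12 | target

**Totals and risks**

Total steps: 12. Longest linear sequence: 12 (from propanal and but-3-en-2-one).

Steps most likely to fail:

1. Step 6. The isomerisation may stop at, or equilibrate with, the trisubstituted 9(10)-ene, and the acid may ionise the allylic lactone C–O bond once the 5(10)-ene has formed. Fallback (conjugation-driven placement of the alkene): the alkene mixture is carried through steps 7–9 without separation, so the fallback sets out from 17 accompanied by its 9(10)-ene isomer F1. Dess–Martin oxidation of the C6 alcohols followed by Et3N converges both isomers on the conjugated 6-oxo-5(10)-ene F2, because the β,γ-enone from F1 moves into conjugation with the C6 ketone. Luche reduction (NaBH4, CeCl3, MeOH, −78 °C) should deliver hydride from the face opposite the cis-fused lactone and give the 6-epi alcohol F3. Mitsunobu inversion with 4-nitrobenzoic acid gives the 4-nitrobenzoate F4 with the target C6 configuration, and K2CO3/MeOH removes the ester to return to the route at 17.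

2. Step 3. The Michael addition of the hindered magnesium enolate may be slower than proton transfer from the acceptor or enolate equilibration. Fallback (two separate operations with a purified enolate precursor): from 4, the same copper-catalysed conjugate addition is run with TMSCl present, and the trimethylsilyl enol ether F5 is isolated. Methyllithium in THF regenerates the salt-free lithium enolate F6, which is added to 6 at −78 °C, the standard way of adding lithium enolates to this furanone, to come back at 9.

3. Step 4. The allylsilane may attack the ring ketone (five-membered ring closure) or lose silicon by protonation before the acetal ionises. Fallback (cation–olefin closure without an allylsilane): from 4, isopropenylmagnesium bromide replaces 7 in the step-3 procedure and gives, through the magnesium enolate F7, the isopropenyl adduct F8. BF3·OEt2 in CH2Cl2 then closes the ring by oxocarbenium–alkene (Prins) cyclisation with loss of a proton, which returns to the route at 10; any endocyclic alkene isomers formed alongside converge in step 6.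

Further compounds

F1 | step 6 | 9(10)-ene isomer of 17 (C5 configuration not defined) | C1C(=O)O[C@@H]2C=C(C)C([C@@H](C)CCCO[Si](C)(C)C(C)(C)C)[C@@H](O)[C@H]12
F2 | step 6 | 6-oxo-5(10)-ene lactone, 1-O-TBS | C1C(=O)O[C@@H]2CC(C)=C([C@@H](C)CCCO[Si](C)(C)C(C)(C)C)C(=O)[C@H]12
F3 | step 6 | 6-epi-17 | C1C(=O)O[C@@H]2CC(C)=C([C@@H](C)CCCO[Si](C)(C)C(C)(C)C)[C@H](O)[C@H]12
F4 | step 6 | 6-O-(4-nitrobenzoyl) derivative of 17 | C1C(=O)O[C@@H]2CC(C)=C([C@@H](C)CCCO[Si](C)(C)C(C)(C)C)[C@@H](OC(=O)c3ccc(cc3)[N+](=O)[O-])[C@H]12
F5 | step 3 | trimethylsilyl enol ether of trans-4-methyl-3-[3-(trimethylsilyl)prop-1-en-2-yl]cyclohexanone | C=C(C[Si](C)(C)C)[C@@H]1[C@@H](C)CCC(O[Si](C)(C)C)=C1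
F6 | step 3 | lithium enolate corresponding to F5 | C=C(C[Si](C)(C)C)[C@@H]1[C@@H](C)CCC(O[Li])=C1
F7 | step 4 | bromomagnesium enolate of trans-3-isopropenyl-4-methylcyclohexanone | C=C(C)[C@@H]1[C@@H](C)CCC(O[Mg]Br)=C1
F8 | step 4 | isopropenyl analogue of 9 | C=C(C)[C@@H]1[C@@H](C)CCC(=O)[C@H]1[C@@H]2CC(=O)O[C@H]2O[C@@H]3C[C@H](C)CC[C@H]3C(C)C
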